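## Retrosynthetic overview

1. The last C–C bond is C11–C12: the C11 enolate of a tricyclic C10 enone (oxepane/cyclohexane half) is alkylated with an (E)-allylic bromide (hydroazulene half). MeLi then makes the C10 carbinol, and the C3 carbinol is corrected by oxidation and CBS reduction.
2. The cyclohexane ring C6–C11 comes from a cheap arene, 4-bromo-2-methylphenol. After O-alkylation, oxidative dearomatization ties O1 and the C3 oxygen to C7 as a spiro-dioxolane ketal of a cyclohexadienone.
3. Key disconnection C5–C6: a 6-exo radical closure of the C5 bromide onto C6 closes the oxepane O1–C2–C3–C4–C5–C6–C7 inside a 6,8-dioxabicyclo[3.2.1]octane and sets the quaternary C6. The enabling feature is the O1–C2–C3–O diol unit of the oxepane: it can clamp C7 as a ketal and so hold the C4–C5 arm over one face of the C6=C11 bond (β-carbon of the C10 dienone) of the dearomatized ring.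
4. The extra C7–O(C3) bond is then cut by SmI2 under stereoelectronic control, and C7–H is set by ionic hydrogenation (trans ring fusion).
5. The hydroazulene comes from (S)-linalool: cyclopentene by RCM, C22–C23 by Ireland–Claisen, the seven-membered ring by sulfone-anion/epoxide closure (C17–C18). Ring order: cyclopentane, cycloheptane; arene to cyclohexadienone plus dioxolane; tetrahydropyran and oxepane together in the key step; tetrahydropyran bridge removed.

Key step: step 6

Remark (numbering of the target used below): O1, C2 (CMe2), C3 (CHOH), C4, C5, C6 (C–Me), C7 (CH–O1), C8, C9, C10 (C(Me)OH), C11 (CH) form the oxepane/cyclohexane half; C12 (CH2) and C13 (=CH) are the link; C14 (ring sp2 C), C15 (CHMe), C16, C17, C18 (ring-fusion CH), C19 (C(Me)OH), C20, C21, C22 (ring-fusion CH), C23 (CMe2) form the hydroazulene.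

Assumption: the C3 carbinol is carried in the 3R configuration as a stereochemical relay, because a ketal bridge from C3 to C7 is only possible on the face anti to the C6 methyl; it is corrected to 3S in steps 22 and 23.

## Route

Step 1
Reactants: 1 4-bromo-2-methylphenol; 2 (S)-3-hydroxydihydrofuran-2(3H)-one
Product: 3 (R)-3-(4-bromo-2-methylphenoxy)dihydrofuran-2(3H)-one
Conditions: PPh3, DIAD, THF, 0 °C to rt
Reagents that add atoms: none
Why: Mitsunobu etherification of an α-hydroxy lactone by a phenol proceeds with SN2 inversion, so the (S)-carbinol gives the (R)-aryl ether carbon that becomes C3.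

Step 2
Reactants: 3 (R)-3-(4-bromo-2-methylphenoxy)dihydrofuran-2(3H)-one
Product: 4 (R)-3-(4-bromo-2-methylphenoxy)-4-methylpentane-1,4-diol
Conditions: MeMgBr (4 equiv), THF, 0 °C to rt; aq NH4Cl
Reagents that add atoms: methylmagnesium bromide, C[Mg]Br
Why: Double Grignard addition to the lactone carbonyl gives the C2 gem-dimethyl carbinol and releases the C5 primary alcohol, while C3 is not touched because carbonyl addition of MeMgBr outruns enolization.

Step 3
Reactants: 4 (R)-3-(4-bromo-2-methylphenoxy)-4-methylpentane-1,4-diol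
Product: 5 (R)-3-(4-hydroxy-2-methylphenoxy)-4-methylpentane-1,4-diol
Conditions: Pd2(dba)3 (2 mol %), tBuXPhos (8 mol %), KOH, 1,4-dioxane/H2O, 100 °C; then aq HCl
Reagents that add atoms: potassium hydroxide, [K+].[OH-]
Why: Palladium-catalysed hydroxylation of the aryl bromide with hydroxide (C–O cross-coupling with a bulky biarylphosphine) installs the para-hydroxyl needed for dearomatization; the aliphatic alcohols should not couple in the aqueous medium.

Step 4
Reactants: 5 (R)-3-(4-hydroxy-2-methylphenoxy)-4-methylpentane-1,4-diol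
Product: 6 (R)-4-[(5-bromo-2-hydroxy-2-methylpentan-3-yl)oxy]-3-methylphenol
Conditions: CBr4, PPh3, CH2Cl2, 0 °C
Reagents that add atoms: carbon tetrabromide, BrC(Br)(Br)Br
Why: Appel reaction; only the primary alcohol is converted (SN2 on the alkoxyphosphonium ion) into the bromide that serves as radical precursor, the tertiary alcohol and the phenol being inert.

Step 5
Reactants: 6 (R)-4-[(5-bromo-2-hydroxy-2-methylpentan-3-yl)oxy]-3-methylphenol
Product: 7 (3R,5R)-3-(2-bromoethyl)-2,2,6-trimethyl-1,4-dioxaspiro[4.5]deca-6,9-dien-8-one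
Conditions: PhI(OAc)2, CH2Cl2/(CF3)2CHOH, 0 °C
Reagents that add atoms: none
Why: Oxidative dearomatization of the para-alkoxyphenol by PhI(OAc)2 with capture of the C7 cation by the tertiary hydroxyl gives the spiro-dioxolane quinone monoketal; the C7 epimer drawn (bromoethyl arm on the side of the methyl-bearing double bond) should prevail because the aryl ether reacts through the conformer that keeps C3–H, not the arm, in the ring plane next to C8–H, and any other epimer is removed by chromatography and can be re-equilibrated with acid.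

Step 6
Reactants: 7 (3R,5R)-3-(2-bromoethyl)-2,2,6-trimethyl-1,4-dioxaspiro[4.5]deca-6,9-dien-8-one
Product: 8 (3R,6R,7R)-tricyclic enone ketal: cyclohex-8-en-10-one ring whose C7 is the ketal carbon of a 6,8-dioxabicyclo[3.2.1]octane (bridges O on C3, O1–C2Me2 and C6(Me)–C5–C4)
Conditions: Bu3SnH (1.3 equiv, syringe pump), AIBN (0.2 equiv), PhH, 80 °C, 0.01 M
Reagents that add atoms: none
Why: Bu3Sn• abstracts bromine from C5 and the primary radical adds 6-exo-trig to C6, the β-carbon of the C10 dienone, after which the C11 α-keto radical takes hydrogen from Bu3SnH (tin hydride radical chain). The closest known reaction type is the acetal-tethered (Ueno–Stork-type) radical cyclization onto cyclohexadienones, a Giese addition that is known to build quaternary carbons when intramolecular. The new bond closes the tetrahydropyran C6–C5–C4–C3–O–C7 in the 6-exo-trig mode and with it the oxepane O1–C2–C3–C4–C5–C6–C7 (formally 7-exo-trig through O1), giving the 6,8-dioxabicyclo[3.2.1]octane. The only new stereocenter, C6, is controlled by C3 through the spiro ketal: the arm can reach C6 only on the ring face that carries the C3 oxygen, so C5 enters syn to that oxygen and the methyl ends anti to it (6R). The step needs regioselectivity for C6 over C8, secured by the C7 configuration of 7 that holds the arm on the C6 side and out of reach of C8 and C11, and cyclization faster than reduction, secured by slow addition of Bu3SnH at high dilution.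

Step 7
Reactants: 9 (S)-(+)-linalool
Product: 10 (S)-1-methylcyclopent-2-en-1-ol
Conditions: second-generation Hoveyda–Grubbs catalyst (1 mol %), CH2Cl2, 40 °C
Reagents that add atoms: none
Why: Ring-closing metathesis of the 1,6-diene releases 2-methylpropene and gives the cyclopentenol without touching the carbinol stereocenter (future C19).

Step 8
Reactants: 10 (S)-1-methylcyclopent-2-en-1-ol
Product: 11 (S)-1-methylcyclopent-2-en-1-yl 2-methylpropanoate
Conditions: n-BuLi, THF, −78 °C; then i-PrCOCl, −78 °C to 0 °C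
Reagents that add atoms: 2-methylpropanoyl chloride, CC(C)C(Cl)=O
Why: O-Acylation of the lithium alkoxide of the tertiary allylic alcohol with the acid chloride gives the ester needed for the sigmatropic step.

Step 9
Reactants: 11 (S)-1-methylcyclopent-2-en-1-yl 2-methylpropanoate
Product: 14 2-methyl-2-[(1R)-3-methylcyclopent-2-en-1-yl]propanoic acid, via silyl ketene acetal 12 (not isolated), via trimethylsilyl ester 13 (not isolated)
Conditions: LiN(i-Pr)2, THF, −78 °C; Me3SiCl, Et3N, −78 °C to 60 °C; then 1 M HCl
Reagents that add atoms: chlorotrimethylsilane, C[Si](C)(C)Cl (its silyl group is present in 12 and 13 only and is lost on work-up)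
Why: Ireland–Claisen rearrangement: the tetrasubstituted silyl ketene acetal rearranges suprafacially across the cyclopentene, so the configuration of the C19–O bond is transferred to the new C22–C23 bond (22R) while the quaternary C23 is formed and the double bond moves to C18=C19.

Step 10
Reactants: 14 2-methyl-2-[(1R)-3-methylcyclopent-2-en-1-yl]propanoic acid
Product: 15 2-methyl-2-[(1R)-3-methylcyclopent-2-en-1-yl]pentan-3-one
Conditions: EtLi (2.5 equiv), Et2O, 0 °C to rt; aq NH4Cl
Reagents that add atoms: ethyllithium, [Li]CC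
Why: Addition of ethyllithium to the lithium carboxylate stops at the dilithio gem-diolate, which collapses to the ethyl ketone only on work-up.

Step 11
Reactants: 15 2-methyl-2-[(1R)-3-methylcyclopent-2-en-1-yl]pentan-3-one
Product: 16 2,4-dimethyl-2-[(1R)-3-methylcyclopent-2-en-1-yl]-6-(phenylsulfonyl)hexan-3-one (C4 epimers of the chain, future C15)
Conditions: LiN(i-Pr)2, THF, −78 °C; phenyl vinyl sulfone, −78 °C to −40 °C; aq NH4Cl
Reagents that add atoms: phenyl vinyl sulfone, C=CS(=O)(=O)c1ccccc1
Why: Michael addition of the kinetic lithium enolate (the CH2 of the ethyl group is the only enolizable position) to the vinyl sulfone adds C16 and C17; C15 is formed as a mixture that is corrected in step 14.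

Step 12
Reactants: 16 2,4-dimethyl-2-[(1R)-3-methylcyclopent-2-en-1-yl]-6-(phenylsulfonyl)hexan-3-one
Product: 17 2,4-dimethyl-2-[(1S,2S,5R)-5-methyl-6-oxabicyclo[3.1.0]hexan-2-yl]-6-(phenylsulfonyl)hexan-3-one (epoxide oxygen trans to the side chain)
Conditions: mCPBA, NaHCO3, CH2Cl2, 0 °C
Reagents that add atoms: 3-chloroperoxybenzoic acid, OOC(=O)c1cccc(Cl)c1
Why: Prilezhaev epoxidation of the trisubstituted alkene should occur on the face opposite the bulky C22 substituent, which places the epoxide oxygen (the future C19 hydroxyl) trans to the side chain.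

Step 13
Reactants: 17 2,4-dimethyl-2-[(1S,2S,5R)-5-methyl-6-oxabicyclo[3.1.0]hexan-2-yl]-6-(phenylsulfonyl)hexan-3-one
Product: 18 (1R,3aR,8aR)-1-hydroxy-1,4,4,6-tetramethyl-8-(phenylsulfonyl)octahydroazulen-5(1H)-one (cis-fused; mixture at C6 and C8 of the azulene)
Conditions: LiN(i-Pr)2 (2.2 equiv), THF/HMPA, −78 °C to rt; aq NH4Cl
Reagents that add atoms: none
Why: Intramolecular SN2 opening of the epoxide at C18 by the sulfonyl carbanion (7-exo-tet epoxide-opening cyclization of a stabilized carbanion) must occur anti to the oxygen and therefore on the face of the tether, giving the cis ring fusion (18R) and the C19 alkoxide trans to the new bond (19R); the second equivalent of base keeps the less nucleophilic ketone enolate from quenching the carbanion.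

Step 14
Reactants: 18 (1R,3aR,8aR)-1-hydroxy-1,4,4,6-tetramethyl-8-(phenylsulfonyl)octahydroazulen-5(1H)-one
Product: 19 (1R,3aR,6R,8aR)-1-hydroxy-1,4,4,6-tetramethyloctahydroazulen-5(1H)-one
Conditions: sodium amalgam Na(Hg) (6 %), Na2HPO4, MeOH/THF, −20 °C to 0 °C; then NaOMe, MeOH, rt
Reagents that add atoms: none
Why: Reductive desulfonylation by sodium amalgam removes the activating group, and methoxide equilibration through the C14 enolate should place the C15 methyl on the convex face of the cis-fused bicycle (15R, cis to the ring-fusion hydrogens).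

Step 15
Reactants: 19 (1R,3aR,6R,8aR)-1-hydroxy-1,4,4,6-tetramethyloctahydroazulen-5(1H)-one
Product: 20 (1R,3aR,6R,8aR)-1,4,4,6-tetramethyl-1-(triethylsilyloxy)octahydroazulen-5(1H)-one
Conditions: Et3SiOTf, 2,6-lutidine, CH2Cl2, −78 °C to 0 °C
Reagents that add atoms: triethylsilyl trifluoromethanesulfonate, CC[Si](CC)(CC)OS(=O)(=O)C(F)(F)F
Why: Silylation of the tertiary alcohol with the silyl triflate protects C19–OH against PBr3 and the enolate chemistry that follow.

Step 16
Reactants: 20 (1R,3aR,6R,8aR)-1,4,4,6-tetramethyl-1-(triethylsilyloxy)octahydroazulen-5(1H)-one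
Product: 21 (1R,3aR,6R,8aR)-1,4,4,6-tetramethyl-1-(triethylsilyloxy)-5-vinyldecahydroazulen-5-ol (C5 epimers of the azulene)
Conditions: CH2=CHMgBr, CeCl3, THF, −78 °C to 0 °C; aq NH4Cl
Reagents that add atoms: vinylmagnesium bromide, C=C[Mg]Br
Why: The vinylcerium reagent adds to the hindered, enolizable C14 ketone without enolization (organocerium 1,2-addition); the configuration of the new carbinol is irrelevant because it is lost in the next step.

Step 17
Reactants: 21 (1R,3aR,6R,8aR)-1,4,4,6-tetramethyl-1-(triethylsilyloxy)-5-vinyldecahydroazulen-5-ol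
Product: 22 (1R,3aR,6R,8aR,E)-5-(2-bromoethylidene)-1,4,4,6-tetramethyl-1-(triethylsilyloxy)decahydroazulene
Conditions: PBr3, pyridine (cat.), Et2O, −10 °C
Reagents that add atoms: phosphorus tribromide, BrP(Br)Br
Why: Allylic transposition of the tertiary vinyl carbinol with PBr3 (SN2′ bromination) gives the primary allylic bromide, the E isomer being favoured because the CH2Br group avoids the C23 gem-dimethyl group (allylic 1,3-strain).

Step 18
Reactants: 8 (3R,6R,7R)-tricyclic enone ketal; 22 (E)-allylic bromide of the hydroazulene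
Product: 24 C11-equatorial coupled enone ketal (11R), via C11-epimeric alkylation product 23 (not isolated)
Conditions: LiN(i-Pr)2, THF, −78 °C; 22, DMPU, −78 °C to 0 °C; then NaOMe, MeOH, rt
Reagents that add atoms: none
Why: The cross-conjugated lithium dienolate of 8 can only form at C11 and is alkylated by the allylic bromide (SN2) on the face anti to the C6 methyl, and methoxide then epimerizes the axial product to the equatorial C11 epimer (11R), which is free of the syn-axial clash with the axial C7–O bond.

Step 19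
Reactants: 24 C11-equatorial coupled enone ketal
Product: 25 enol ether ketone: oxepane O1–C7=C8 enol ether, C10 ketone, free (3R)-hydroxyl
Conditions: SmI2 (2.5 equiv), THF/MeOH, −78 °C
Reagents that add atoms: none
Why: Two-electron reduction of the enone by SmI2 generates carbanion character at C8, which expels the axial C7–O(C3) bond that is aligned with the π system (reductive γ-elimination of a γ-alkoxy enone) while the equatorial C7–O1 bond stays, so the tetrahydropyran bridge opens, the C3 hydroxyl is released and kinetic protonation at C9 leaves the cyclic enol ether.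

Step 20
Reactants: 25 enol ether ketone
Product: 26 trans-fused oxepane ketone (7R) with (3R)-hydroxyl
Conditions: Et3SiH, CF3CO2H, CH2Cl2, −78 °C to −40 °C
Reagents that add atoms: none
Why: Ionic hydrogenation: protonation of the enol ether at C8 gives the cyclic oxocarbenium ion and Et3SiH delivers hydride to C7 axially, anti to the angular C6 methyl, which sets 7R and the trans ring fusion (as in reductive etherifications of fused cyclic ethers).

Step 21
Reactants: 26 trans-fused oxepane ketone
Product: 27 3-epi-diol (3R,10S), C19 triethylsilyl ether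
Conditions: MeLi (4 equiv), CeCl3, THF, −78 °C; aq NH4Cl
Reagents that add atoms: methyllithium, [Li]C
Why: MeLi–CeCl3 adds to the C10 ketone from the equatorial direction because the axial trajectory is blocked by the syn-axial C6 methyl, giving the axial tertiary alcohol (10S); the free C3 hydroxyl only consumes one equivalent of reagent.

Step 22
Reactants: 27 3-epi-diol
Product: 28 C3 ketone (oxepan-3-one), C19 triethylsilyl ether
Conditions: Dess–Martin periodinane, NaHCO3, CH2Cl2, rt
Reagents that add atoms: none
Why: Dess–Martin oxidation of the only secondary alcohol gives the C3 ketone and erases the relay stereocenter; the tertiary alcohols cannot react.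

Step 23
Reactants: 28 C3 ketone
Product: 29 C19 triethylsilyl ether of the target (3S)
Conditions: (R)-2-methyl-CBS-oxazaborolidine, catecholborane, toluene, −78 °C; then MeOH, aq NaOH
Reagents that add atoms: none
Why: Corey–Bakshi–Shibata reduction under reagent control (large quaternary C2 against small C4H2) delivers hydride to the face anti to the C6 methyl and gives the 3S alcohol; catecholborane leaves the trisubstituted alkene untouched.

Step 24
Reactants: 29 C19 triethylsilyl ether of the target
Product: 30 target, (3S,6R,7R,10S,11R,13E,15R,18R,19R,22R) in the numbering above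
Conditions: Bu4NF, THF, 40 °C
Reagents that add atoms: none
Why: Fluoride cleaves the tertiary triethylsilyl ether (Si–F bond formation) to release the C19 hydroxyl and give the target.

## Compound list

1 | 4-bromo-2-methylphenol | Cc1cc(Br)ccc1O | starting material
2 | (S)-3-hydroxydihydrofuran-2(3H)-one | O[C@H]1CCOC1=O | starting material
3 | (R)-3-(4-bromo-2-methylphenoxy)dihydrofuran-2(3H)-one | Cc1cc(Br)ccc1O[C@@H]1CCOC1=O | intermediate
4 | (R)-3-(4-bromo-2-methylphenoxy)-4-methylpentane-1,4-diol | Cc1cc(Br)ccc1O[C@H](CCO)C(C)(C)O | intermediate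
5 | (R)-3-(4-hydroxy-2-methylphenoxy)-4-methylpentane-1,4-diol | Cc1cc(O)ccc1O[C@H](CCO)C(C)(C)O | intermediate
6 | (R)-4-[(5-bromo-2-hydroxy-2-methylpentan-3-yl)oxy]-3-methylphenol | Cc1cc(O)ccc1O[C@H](CCBr)C(C)(C)O | intermediate
7 | (3R,5R)-3-(2-bromoethyl)-2,2,6-trimethyl-1,4-dioxaspiro[4.5]deca-6,9-dien-8-one | O=C1C=C(C)[C@]2(C=C1)O[C@H](CCBr)C(C)(C)O2 | intermediate
8 | (3R,6R,7R)-tricyclic enone ketal (6,8-dioxabicyclo[3.2.1]octane fused to cyclohexenone) | O=C1C[C@@]2(C)CC[C@H]3O[C@@]2(OC3(C)C)C=C1 | intermediate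
9 | (S)-(+)-linalool | C=C[C@@](C)(O)CCC=C(C)C | starting material
10 | (S)-1-methylcyclopent-2-en-1-ol | C[C@@]1(O)C=CCC1 | intermediate
11 | (S)-1-methylcyclopent-2-en-1-yl 2-methylpropanoate | C[C@@]1(OC(=O)C(C)C)C=CCC1 | intermediate
12 | trimethylsilyl ketene acetal of 11 | C[C@@]1(OC(O[Si](C)(C)C)=C(C)C)C=CCC1 | intermediate
13 | trimethylsilyl 2-methyl-2-[(1R)-3-methylcyclopent-2-en-1-yl]propanoate | CC1=C[C@@H](CC1)C(C)(C)C(=O)O[Si](C)(C)C | intermediate
14 | 2-methyl-2-[(1R)-3-methylcyclopent-2-en-1-yl]propanoic acid | CC1=C[C@@H](CC1)C(C)(C)C(O)=O | intermediate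
15 | 2-methyl-2-[(1R)-3-methylcyclopent-2-en-1-yl]pentan-3-one | CC1=C[C@@H](CC1)C(C)(C)C(=O)CC | intermediate
16 | 2,4-dimethyl-2-[(1R)-3-methylcyclopent-2-en-1-yl]-6-(phenylsulfonyl)hexan-3-one | CC1=C[C@@H](CC1)C(C)(C)C(=O)C(C)CCS(=O)(=O)c1ccccc1 | intermediate
17 | 2,4-dimethyl-2-[(1S,2S,5R)-5-methyl-6-oxabicyclo[3.1.0]hexan-2-yl]-6-(phenylsulfonyl)hexan-3-one | C[C@@]12CC[C@@H](C(C)(C)C(=O)C(C)CCS(=O)(=O)c3ccccc3)[C@@H]1O2 | intermediate
18 | (1R,3aR,8aR)-1-hydroxy-1,4,4,6-tetramethyl-8-(phenylsulfonyl)octahydroazulen-5(1H)-one | CC1CC(S(=O)(=O)c3ccccc3)[C@@H]2[C@@H](CC[C@@]2(C)O)C(C)(C)C1=O | intermediate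
19 | (1R,3aR,6R,8aR)-1-hydroxy-1,4,4,6-tetramethyloctahydroazulen-5(1H)-one | C[C@@H]1CC[C@@H]2[C@@H](CC[C@@]2(C)O)C(C)(C)C1=O | intermediate
20 | (1R,3aR,6R,8aR)-1,4,4,6-tetramethyl-1-(triethylsilyloxy)octahydroazulen-5(1H)-one | C[C@@H]1CC[C@@H]2[C@@H](CC[C@@]2(C)O[Si](CC)(CC)CC)C(C)(C)C1=O | intermediate
21 | (1R,3aR,6R,8aR)-1,4,4,6-tetramethyl-1-(triethylsilyloxy)-5-vinyldecahydroazulen-5-ol | C[C@@H]1CC[C@@H]2[C@@H](CC[C@@]2(C)O[Si](CC)(CC)CC)C(C)(C)C1(O)C=C | intermediate
22 | (1R,3aR,6R,8aR,E)-5-(2-bromoethylidene)-1,4,4,6-tetramethyl-1-(triethylsilyloxy)decahydroazulene | C[C@@H]1CC[C@@H]2[C@@H](CC[C@@]2(C)O[Si](CC)(CC)CC)C(C)(C)/C1=C/CBr | intermediate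
23 | C11-epimeric (axial) coupled enone ketal | C[C@@H]1CC[C@@H]2[C@@H](CC[C@@]2(C)O[Si](CC)(CC)CC)C(C)(C)/C1=C/C[C@H]1[C@@]2(C)CC[C@H]3O[C@@]2(OC3(C)C)C=CC1=O | intermediate
24 | C11-equatorial coupled enone ketal (11R) | C[C@@H]1CC[C@@H]2[C@@H](CC[C@@]2(C)O[Si](CC)(CC)CC)C(C)(C)/C1=C/C[C@@H]1[C@@]2(C)CC[C@H]3O[C@@]2(OC3(C)C)C=CC1=O | intermediate
25 | enol ether ketone (C7=C8 enol ether in the oxepane, C10 ketone, 3R alcohol) | C[C@@H]1CC[C@@H]2[C@@H](CC[C@@]2(C)O[Si](CC)(CC)CC)C(C)(C)/C1=C/C[C@@H]1[C@@]2(C)CC[C@@H](O)C(C)(C)OC2=CCC1=O | intermediate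
26 | trans-fused oxepane ketone (7R, 3R alcohol) | C[C@@H]1CC[C@@H]2[C@@H](CC[C@@]2(C)O[Si](CC)(CC)CC)C(C)(C)/C1=C/C[C@@H]1[C@@]2(C)CC[C@@H](O)C(C)(C)O[C@@H]2CCC1=O | intermediate
27 | 3-epi-diol (3R,10S), C19 triethylsilyl ether | C[C@@H]1CC[C@@H]2[C@@H](CC[C@@]2(C)O[Si](CC)(CC)CC)C(C)(C)/C1=C/C[C@@H]1[C@@]2(C)CC[C@@H](O)C(C)(C)O[C@@H]2CC[C@]1(C)O | intermediate
28 | C3 ketone, C19 triethylsilyl ether | C[C@@H]1CC[C@@H]2[C@@H](CC[C@@]2(C)O[Si](CC)(CC)CC)C(C)(C)/C1=C/C[C@@H]1[C@@]2(C)CCC(=O)C(C)(C)O[C@@H]2CC[C@]1(C)O | intermediate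
29 | C19 triethylsilyl ether of the target | C[C@@H]1CC[C@@H]2[C@@H](CC[C@@]2(C)O[Si](CC)(CC)CC)C(C)(C)/C1=C/C[C@@H]1[C@@]2(C)CC[C@H](O)C(C)(C)O[C@@H]2CC[C@]1(C)O | intermediate
30 | target CNP0167890.3 | C[C@@H]1CC[C@@H]2[C@@H](CC[C@@]2(C)O)C(C)(C)/C1=C/C[C@@H]1[C@@]2(C)CC[C@H](O)C(C)(C)O[C@@H]2CC[C@]1(C)O | target

## Step count and risks

Total step count: 24. Longest linear sequence: 18 steps (steps 7 to 24, from (S)-linalool).

Three steps most likely to fail:

Step 13. The ketone enolate, not the sulfonyl carbanion, may engage the epoxide (five-membered ring closure through carbon or oxygen), or proton transfer may stall the slow seven-membered ring closure. The fallback removes the ketone before ring closure. Starting from 16, LiAlH4 reduction gives the C14 alcohol F1, and t-BuMe2SiOTf with 2,6-lutidine gives the silyl ether F2. mCPBA then gives the epoxide F3. n-BuLi (1.1 equiv) in THF/HMPA now forms only the sulfonyl carbanion and closes the ring to the bicyclic silyl ether F4. Bu4NF releases the diol F5, and Dess–Martin oxidation of its secondary hydroxyl returns to 18.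

Step 19. Electron transfer may take another course: cleavage of the C7–O1 bond, reduction of the C10 ketone, or protonation of the dienolate at C7. The fallback is hydride-based. From 24, conjugate reduction with [(Ph3P)CuH]6 gives the saturated ketone ketal F6, and MeLi/CeCl3 gives the tertiary alcohol ketal F7. i-Bu2AlH in CH2Cl2 then opens the bridged ketal at the less hindered oxygen on C3 with delivery of hydride to C7 on the same face (reductive ketal cleavage with retention). This rejoins the route at 27 and skips 25 and 26.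

Step 6. Hydrogen transfer from Bu3SnH to the primary radical, or a 1,5-hydrogen shift from a C2 methyl, may outrun addition to the fully substituted C6. The fallback replaces the radical chain by a nickel-catalysed reductive conjugate addition of the alkyl bromide. From 7, NiCl2(dme), neocuproine, Mn powder and Et3SiCl in DMF give the triethylsilyl dienol ether F8, and dilute HCl in THF returns 8.

Further compounds
F1 | step 13 | 2,4-dimethyl-2-[(1R)-3-methylcyclopent-2-en-1-yl]-6-(phenylsulfonyl)hexan-3-ol | CC1=C[C@@H](CC1)C(C)(C)C(O)C(C)CCS(=O)(=O)c1ccccc1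
F2 | step 13 | tert-butyldimethylsilyl ether of F1 | CC1=C[C@@H](CC1)C(C)(C)C(O[Si](C)(C)C(C)(C)C)C(C)CCS(=O)(=O)c1ccccc1
F3 | step 13 | epoxide of F2 (oxygen trans to the side chain) | C[C@@]12CC[C@@H](C(C)(C)C(O[Si](C)(C)C(C)(C)C)C(C)CCS(=O)(=O)c3ccccc3)[C@@H]1O2
F4 | step 13 | cis-fused bicyclic sulfone, C14 silyl ether, C19 alcohol | CC1CC(S(=O)(=O)c3ccccc3)[C@@H]2[C@@H](CC[C@@]2(C)O)C(C)(C)C1O[Si](C)(C)C(C)(C)C
F5 | step 13 | cis-fused bicyclic sulfone diol | CC1CC(S(=O)(=O)c3ccccc3)[C@@H]2[C@@H](CC[C@@]2(C)O)C(C)(C)C1O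
F6 | step 19 | saturated C10 ketone with intact bridged ketal | C[C@@H]1CC[C@@H]2[C@@H](CC[C@@]2(C)O[Si](CC)(CC)CC)C(C)(C)/C1=C/C[C@@H]1[C@@]2(C)CC[C@H]3O[C@@]2(OC3(C)C)CCC1=O
F7 | step 19 | C10 tertiary alcohol (10S) with intact bridged ketal | C[C@@H]1CC[C@@H]2[C@@H](CC[C@@]2(C)O[Si](CC)(CC)CC)C(C)(C)/C1=C/C[C@@H]1[C@@]2(C)CC[C@H]3O[C@@]2(OC3(C)C)CC[C@]1(C)O
F8 | step 6 | triethylsilyl dienol ether of 8 | CC[Si](CC)(CC)OC1=C[C@@]2(C)CC[C@H]3O[C@@]2(OC3(C)C)C=C1
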